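**Retrosynthetic overview**
- The target is cut at its two ester C–O bonds into (2E,6E)-2,6-dimethylocta-2,6-dienedioic acid (from geranyl acetate) and two molecules of the C6-epimeric amino alcohol; a double Mitsunobu esterification joins them with inversion at C6.
- The amino alcohol is traced to an N-Boc bicyclic ketone: the C4 methyl is read as a former C4 ketone (methylenation, then hydrogenation from the convex face) and the C6 oxygen as a former exocyclic methylene (ozonolysis).
- Key disconnection: the cyclopentane is opened across C5–C4a and C7–C7a into a methyl-substituted trimethylenemethane (C5–C6(=CH2)–C7(CH3)) and a bought six-membered aza-enone. The piperidine ring is present from the start; the cyclopentane is the only ring formed (step 3).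
- Enabling feature: C5, C6 and C7 of the cyclopentane form a three-carbon unit, oxygenated at its central carbon, whose two ends sit on the adjacent ring-fusion carbons C4a and C7a of the piperidine. With C4 as a carbonyl, C4a–C7a is the C=C of a cyclic enone whose β carbon (C7a) accepts the methyl-bearing nucleophilic terminus and whose α carbon (C4a) closes the ring.

Key step: step 3

Remark: the ligand enantiomer in step 3 is taken to be the one that delivers the (4aR,7aS) cycloadduct, and C7, which may form there as an epimer mixture, is drawn as the expected trans (7S) isomer and is equilibrated after step 6.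

Ring numbering throughout is that of cyclopenta[c]pyridine (C1, N2, C3, C4, C4a, C5, C6, C7, C7a).

**Step 1**
Reactants: 1 (2-bromoprop-2-en-1-yl)trimethylsilane
Product: 3 3-[(trimethylsilyl)methyl]but-3-en-2-ol (racemic), via Grignard reagent 2 (not isolated)
Conditions: Mg, THF, reflux; then CH3CHO, 0 °C; H2O work-up
Reagents that add atoms: acetaldehyde, CC=O
Why: Grignard formation from the vinyl bromide and 1,2-addition to acetaldehyde should give the secondary allylic alcohol, whose stereocentre is racemic and is erased in step 3.

**Step 2**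
Reactants: 3 3-[(trimethylsilyl)methyl]but-3-en-2-ol
Product: 4 3-[(trimethylsilyl)methyl]but-3-en-2-yl acetate (racemic)
Conditions: Ac2O, pyridine, DMAP (cat.), CH2Cl2, rt
Reagents that add atoms: acetic anhydride, CC(=O)OC(C)=O
Why: DMAP-catalysed acetylation installs the allylic leaving group of the trimethylenemethane donor.

**Step 3**
Reactants: 4 3-[(trimethylsilyl)methyl]but-3-en-2-yl acetate (1.5 equiv); 5 tert-butyl 3-oxo-3,6-dihydropyridine-1(2H)-carboxylate
Product: 8 tert-butyl (4aR,7S,7aS)-7-methyl-6-methylidene-4-oxooctahydro-2H-cyclopenta[c]pyridine-2-carboxylate, via methyl-TMM palladium zwitterion 6 (not isolated), via Michael-adduct zwitterion 7 (not isolated)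
Conditions: Pd(dba)2 (5 mol %), the appropriate enantiomer of the phosphoramidite from BINOL and trans-2,5-diphenylpyrrolidine of like configuration (10 mol %), toluene, 45 °C
Reagents that add atoms: none
Why: Proposed new method: oxidative addition of zerovalent palladium to acetate 4 and desilylation by the acetate should give zwitterion 6, whose methyl-bearing carbon (the terminus through which substituted TMM–palladium complexes react) adds to the enone β carbon C7a to give 7, and the enolate carbon C4a of 7 then attacks the η3-allyl terminus C5, closing the cyclopentane by intramolecular allylic alkylation (a stepwise Michael/ring-closure [3+2]). The closest known reactions are the racemic palladium–TMM cycloaddition of methyl-substituted donors to 2-cyclopentenone and the phosphoramidite-controlled enantioselective palladium–TMM cycloadditions to acyclic and exocyclic enones; the extension is enantiofacial control on an endocyclic cis-enone. The cis ring fusion (C4a, C7a) is enforced because the allyl arm on C7a can only reach C4a of the six-membered enolate on the same face, and the absolute sense is set by the chiral phosphoramidite in the Michael step. C7 is set relative to C7a in the same Michael step (trans expected) and remains correctable because it becomes α to the C6 ketone after step 4. The step needs 1,4- over 1,2-addition and cycloaddition over proton transfer from the acidic C3–H2; the inductively activated β carbon (allylic to the carbamate nitrogen) and the absence of Lewis-acid co-catalysts should favour the former.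

**Step 4**
Reactants: 8 tert-butyl (4aR,7S,7aS)-7-methyl-6-methylidene-4-oxooctahydro-2H-cyclopenta[c]pyridine-2-carboxylate
Product: 10 tert-butyl (4aR,7S,7aS)-7-methyl-4,6-dioxooctahydro-2H-cyclopenta[c]pyridine-2-carboxylate, via ozonide 9 (not isolated)
Conditions: O3, CH2Cl2, −78 °C; then Me2S, −78 °C to rt
Reagents that add atoms: ozone, [O-][O+]=O
Why: Ozonolysis with reductive work-up should cleave the only C=C to the C6 ketone, the carbamate and the C4 ketone being inert.

**Step 5**
Reactants: 10 tert-butyl (4aR,7S,7aS)-7-methyl-4,6-dioxooctahydro-2H-cyclopenta[c]pyridine-2-carboxylate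
Product: 11 tert-butyl (4aR,7S,7aR)-7-methyl-4-methylidene-6-oxooctahydro-2H-cyclopenta[c]pyridine-2-carboxylate
Conditions: Ph3PCH3Br (1.1 equiv), KOtBu (1.05 equiv), THF, −78 to 0 °C
Reagents that add atoms: methyltriphenylphosphonium bromide, C[P+](c1ccccc1)(c1ccccc1)c1ccccc1.[Br-]
Why: Wittig methylenation should occur selectively at the C4 ketone, which lies in the six-membered ring, is inductively activated by the α-carbamate nitrogen and is less hindered than the α-methyl-substituted cyclopentanone C6.

**Step 6**
Reactants: 11 tert-butyl (4aR,7S,7aR)-7-methyl-4-methylidene-6-oxooctahydro-2H-cyclopenta[c]pyridine-2-carboxylate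
Product: 12 tert-butyl (4R,4aS,7S,7aR)-4,7-dimethyl-6-oxooctahydro-2H-cyclopenta[c]pyridine-2-carboxylate
Conditions: H2 (1 atm), 10% Pd/C, EtOAc, rt; then NaOMe (0.1 equiv), MeOH, rt
Reagents that add atoms: none
Why: Heterogeneous hydrogenation should deliver hydrogen to the exocyclic alkene from the convex face (the face of H4a and H7a), placing the C4 methyl cis to C5, and the brief base treatment equilibrates C7, now the only epimerisable stereocentre, to the trans (7S) arrangement.

**Step 7**
Reactants: 12 tert-butyl (4R,4aS,7S,7aR)-4,7-dimethyl-6-oxooctahydro-2H-cyclopenta[c]pyridine-2-carboxylate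
Product: 14 (4R,4aS,6S,7S,7aR)-2,4,7-trimethyloctahydro-1H-cyclopenta[c]pyridin-6-ol, via N-Boc alcohol 13 (not isolated)
Conditions: LiAlH4 (excess), THF, 0 °C, then reflux; H2O/aq. NaOH work-up
Reagents that add atoms: none
Why: LiAlH4 should first reduce the C6 ketone by hydride attack on the convex face, giving the (6S) alcohol trans to the C7 methyl, and then on heating reduce the Boc carbamate to the N-methyl group.

**Step 8**
Reactants: 15 (2E)-3,7-dimethylocta-2,6-dien-1-yl acetate (geranyl acetate)
Product: 16 (2E,6E)-8-hydroxy-3,7-dimethylocta-2,6-dien-1-yl acetate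
Conditions: SeO2 (cat.), tBuOOH (70% aq.), salicylic acid (cat.), CH2Cl2, rt
Reagents that add atoms: tert-butyl hydroperoxide, CC(C)(C)OO
Why: Catalytic SeO2 allylic oxidation (ene reaction, then [2,3]-sigmatropic shift) is selective for the (E)-methyl group of the terminal trisubstituted alkene and gives the (E)-allylic alcohol.

**Step 9**
Reactants: 16 (2E,6E)-8-hydroxy-3,7-dimethylocta-2,6-dien-1-yl acetate
Product: 17 (2E,6E)-2,6-dimethylocta-2,6-diene-1,8-diol
Conditions: K2CO3 (cat.), MeOH, rt
Reagents that add atoms: none
Why: Base-catalysed transesterification removes the acetate without touching the alkenes.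

**Step 10**
Reactants: 17 (2E,6E)-2,6-dimethylocta-2,6-diene-1,8-diol
Product: 18 (2E,6E)-2,6-dimethylocta-2,6-dienedial
Conditions: activated MnO2 (excess), CH2Cl2, rt
Reagents that add atoms: none
Why: MnO2 oxidises both allylic alcohols to the enals with retention of alkene geometry.

**Step 11**
Reactants: 18 (2E,6E)-2,6-dimethylocta-2,6-dienedial
Product: 19 (2E,6E)-2,6-dimethylocta-2,6-dienedioic acid
Conditions: NaClO2, NaH2PO4, 2-methylbut-2-ene, tBuOH/H2O, rt
Reagents that add atoms: sodium chlorite, [Na+].[O-]Cl=O
Why: Pinnick oxidation converts both enals into the conjugated acids without alkene isomerisation, the hypochlorite by-product being scavenged by the alkene additive.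

**Step 12**
Reactants: 14 (4R,4aS,6S,7S,7aR)-2,4,7-trimethyloctahydro-1H-cyclopenta[c]pyridin-6-ol (2.2 equiv); 19 (2E,6E)-2,6-dimethylocta-2,6-dienedioic acid
Product: 20 bis[(4R,4aS,6R,7S,7aR)-2,4,7-trimethyloctahydro-1H-cyclopenta[c]pyridin-6-yl] (2E,6E)-2,6-dimethylocta-2,6-dienedioate (CNP0240822.3)
Conditions: PPh3 (3 equiv), DIAD (3 equiv), THF, 0 °C to rt
Reagents that add atoms: none
Why: In this double Mitsunobu esterification each carboxylate displaces the C6 oxyphosphonium group by SN2 with inversion, turning (6S) into the (6R) ester configuration of the target, and because the conjugated acids act only as nucleophiles their alkene position and geometry are preserved.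

**Compound list**
1 | (2-bromoprop-2-en-1-yl)trimethylsilane | C=C(Br)C[Si](C)(C)C | starting material
2 | [3-(trimethylsilyl)prop-1-en-2-yl]magnesium bromide | C=C([Mg]Br)C[Si](C)(C)C | intermediate (not isolated)
3 | 3-[(trimethylsilyl)methyl]but-3-en-2-ol (racemic) | CC(O)C(=C)C[Si](C)(C)C | intermediate
4 | 3-[(trimethylsilyl)methyl]but-3-en-2-yl acetate (racemic) | CC(OC(C)=O)C(=C)C[Si](C)(C)C | intermediate
5 | tert-butyl 3-oxo-3,6-dihydropyridine-1(2H)-carboxylate | O=C1C=CCN(C(=O)OC(C)(C)C)C1 | starting material
6 | zwitterionic (η3-2-methylidenebutane-1,3-diyl)palladium complex [Pd(C5H8)L2], phosphoramidite ligands L omitted | C[CH-]C(=C)C[Pd+] | intermediate (not isolated)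
7 | zwitterionic Michael adduct: enolate of 5 carrying at its former β carbon the (η3-allyl)palladium unit, ligands omitted | [O-]C1=C[C@H]([C@H](C)C(=C)C[Pd+])CN(C(=O)OC(C)(C)C)C1 | intermediate (not isolated)
8 | tert-butyl (4aR,7S,7aS)-7-methyl-6-methylidene-4-oxooctahydro-2H-cyclopenta[c]pyridine-2-carboxylate | C=C1C[C@@H]2[C@@H](CN(C(=O)OC(C)(C)C)CC2=O)[C@@H]1C | intermediate
9 | spiro-1,2,4-trioxolane (ozonide) at C6 of 8, mixture at the spiro carbon | C1OC2(OO1)C[C@@H]3[C@@H](CN(C(=O)OC(C)(C)C)CC3=O)[C@@H]2C | intermediate (not isolated)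
10 | tert-butyl (4aR,7S,7aS)-7-methyl-4,6-dioxooctahydro-2H-cyclopenta[c]pyridine-2-carboxylate | O=C1C[C@@H]2[C@@H](CN(C(=O)OC(C)(C)C)CC2=O)[C@@H]1C | intermediate
11 | tert-butyl (4aR,7S,7aR)-7-methyl-4-methylidene-6-oxooctahydro-2H-cyclopenta[c]pyridine-2-carboxylate | O=C1C[C@@H]2[C@@H](CN(C(=O)OC(C)(C)C)CC2=C)[C@@H]1C | intermediate
12 | tert-butyl (4R,4aS,7S,7aR)-4,7-dimethyl-6-oxooctahydro-2H-cyclopenta[c]pyridine-2-carboxylate | O=C1C[C@@H]2[C@@H](CN(C(=O)OC(C)(C)C)C[C@@H]2C)[C@@H]1C | intermediate
13 | tert-butyl (4R,4aS,6S,7S,7aR)-6-hydroxy-4,7-dimethyloctahydro-2H-cyclopenta[c]pyridine-2-carboxylate | O[C@H]1C[C@@H]2[C@@H](CN(C(=O)OC(C)(C)C)C[C@@H]2C)[C@@H]1C | intermediate (not isolated)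
14 | (4R,4aS,6S,7S,7aR)-2,4,7-trimethyloctahydro-1H-cyclopenta[c]pyridin-6-ol (6-epi-incarvilline) | O[C@H]1C[C@@H]2[C@@H](CN(C)C[C@@H]2C)[C@@H]1C | intermediate
15 | (2E)-3,7-dimethylocta-2,6-dien-1-yl acetate (geranyl acetate) | CC(C)=CCC/C(C)=C/COC(C)=O | starting material
16 | (2E,6E)-8-hydroxy-3,7-dimethylocta-2,6-dien-1-yl acetate | OC/C(C)=C/CC/C(C)=C/COC(C)=O | intermediate
17 | (2E,6E)-2,6-dimethylocta-2,6-diene-1,8-diol | OC/C(C)=C/CC/C(C)=C/CO | intermediate
18 | (2E,6E)-2,6-dimethylocta-2,6-dienedial | O=C/C(C)=C/CC/C(C)=C/C=O | intermediate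
19 | (2E,6E)-2,6-dimethylocta-2,6-dienedioic acid | OC(=O)/C(C)=C/CC/C(C)=C/C(=O)O | intermediate
20 | bis[(4R,4aS,6R,7S,7aR)-2,4,7-trimethyloctahydro-1H-cyclopenta[c]pyridin-6-yl] (2E,6E)-2,6-dimethylocta-2,6-dienedioate | C/C(=C\C(=O)O[C@@H]1C[C@@H]2[C@@H](CN(C)C[C@@H]2C)[C@@H]1C)CC/C=C(\C)C(=O)O[C@@H]1C[C@@H]2[C@@H](CN(C)C[C@@H]2C)[C@@H]1C | target

**Total step count:** 12 (steps 1–7 to the amino alcohol, steps 8–11 to the diacid, step 12 for the coupling).
**Longest linear sequence:** 8 steps (1, 2, 3, 4, 5, 6, 7, 12).

**Steps most likely to fail**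

Step 3. The chiral palladium–TMM complex may not discriminate well between the two faces of an endocyclic cis-enone, and the basic zwitterion may be quenched by proton transfer from C3–H2 before it adds. The fallback separates the construction of the ring from the control of absolute configuration. It sets out from 4 and 5: the cycloaddition is run with the achiral system Pd(OAc)2/P(OiPr)3 in THF at reflux, the conditions long used for methyl-substituted donors and cyclic enones, and should give the racemic cycloadduct F1. The enantiomers of F1 are then separated by preparative chromatography on a chiral stationary phase, and the (4aR,7S,7aS) enantiomer rejoins the route at 8.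

Step 5. The ylide may not distinguish the two ketones cleanly (olefination at C6 or at both carbonyls), and its basicity may enolise the diketone and epimerise C4a. The fallback avoids any stage at which two ketones are present; it sets out from 8. Addition of MeMgBr/CeCl3 in THF at −78 °C to the only ketone should give the tertiary alcohol F2. Ozonolysis (O3, CH2Cl2, −78 °C; Me2S) then gives the hydroxy ketone F3, which may rest as a bridged hemiketal. Burgess dehydration (methyl N-(triethylammoniosulfonyl)carbamate, benzene, 50 °C), a syn elimination that cannot involve the anti H4a, should give the enecarbamate F4; any exocyclic isomer is compound 11. Hydrogenation (H2, Pd/C, EtOAc) from the convex face, followed by the NaOMe equilibration of step 6, returns to the route at 12.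

Step 12. The second esterification may stall at the monoester stage, and the activated, hindered C6 oxyphosphonium may eliminate or be intercepted by the ring nitrogen before the weakly acidic conjugated carboxylate attacks. The fallback inverts C6 first with a strong acid partner and then forms the esters by acyl transfer with retention; it sets out from 14. Mitsunobu reaction with 4-nitrobenzoic acid (PPh3, DIAD, THF) should give the inverted 4-nitrobenzoate F5, and hydrolysis (LiOH, THF/H2O) the (6R) alcohol F6. Steglich esterification of 19 with F6 (2.2 equiv; EDC, DMAP (cat.), CH2Cl2, 0 °C) returns to the route at 20.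

**Further compounds**
F1 | step 3 | racemic tert-butyl (4aR*,7S*,7aS*)-7-methyl-6-methylidene-4-oxooctahydro-2H-cyclopenta[c]pyridine-2-carboxylate (both enantiomers) | C=C1C[C@@H]2[C@@H](CN(C(=O)OC(C)(C)C)CC2=O)[C@@H]1C.C=C1C[C@H]2[C@H](CN(C(=O)OC(C)(C)C)CC2=O)[C@H]1C
F2 | step 5 | tert-butyl (4R,4aR,7S,7aS)-4-hydroxy-4,7-dimethyl-6-methylideneoctahydro-2H-cyclopenta[c]pyridine-2-carboxylate | C=C1C[C@@H]2[C@@H](CN(C(=O)OC(C)(C)C)C[C@]2(C)O)[C@@H]1C
F3 | step 5 | tert-butyl (4R,4aR,7S,7aR)-4-hydroxy-4,7-dimethyl-6-oxooctahydro-2H-cyclopenta[c]pyridine-2-carboxylate | O=C1C[C@@H]2[C@@H](CN(C(=O)OC(C)(C)C)C[C@]2(C)O)[C@@H]1C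
F4 | step 5 | tert-butyl (4aR,7S,7aR)-4,7-dimethyl-6-oxo-1,4a,5,6,7,7a-hexahydro-2H-cyclopenta[c]pyridine-2-carboxylate | O=C1C[C@@H]2[C@@H](CN(C(=O)OC(C)(C)C)C=C2C)[C@@H]1C
F5 | step 12 | (4R,4aS,6R,7S,7aR)-2,4,7-trimethyloctahydro-1H-cyclopenta[c]pyridin-6-yl 4-nitrobenzoate | O=C(O[C@@H]1C[C@@H]2[C@@H](CN(C)C[C@@H]2C)[C@@H]1C)c1ccc(cc1)[N+](=O)[O-]
F6 | step 12 | (4R,4aS,6R,7S,7aR)-2,4,7-trimethyloctahydro-1H-cyclopenta[c]pyridin-6-ol (incarvilline) | O[C@@H]1C[C@@H]2[C@@H](CN(C)C[C@@H]2C)[C@@H]1C
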